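Readings and results come from a simulation for substances that don't exist; scatter was added.

**Early readings.** Early in the green run, J at 15.1% and Q at 84.4% still sum to 99.5%, so I read Q + Z → J and try second order. Integrated to each run's last reading, this gives 0.573 /M/h at −18 °C and 5.63 /M/h at 10 °C. The activation energy is 49.0 kJ/mol.

all flasks: Z 0.165 M
- violet: Q 0.15 M; temperature −18 °C; run made earlier
- green: Q 0.24 M; temperature 10 °C; run made earlier
- cedar: Q 0.11 M; temperature −30 °C; time 20 h
- alder: Q 0.11 M; temperature 20 °C; time 20 h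
- birch: Q 0.11 M; temperature −5 °C; time 20 h

violet run (percent of the Q charged)

| time / h | J / % | D / % | Q / % |
|---|---|---|---|
| 0.333 | 2.9 | 0.1 | 97.0 |
| 1.00 | 8.1 | 0 | 91.2 |
| 1.50 | 13.1 | 0.2 | 86.7 |
| 3.00 | 22.3 | 0.3 | 77.4 |
| 4.00 | 28.4 | 0.1 | 71.0 |
| 6.00 | 36.9 | 0.4 | 63.2 |

green run (percent of the Q charged)

| time / min | J / % | D / % | Q / % |
|---|---|---|---|
| 12.0 | 15.1 | 0.8 | 84.4 |
| 25.0 | 25.6 | 1.0 | 73.1 |
| 40.0 | 33.3 | 1.8 | 64.8 |
| 50.0 | 37.1 | 2.3 | 59.8 |
| 60.0 | 38.4 | 3.3 | 56.4 |
| 80.0 | 40.8 | 3.5 | 51.4 |
| 90.0 | 42.3 | 3.2 | 49.2 |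

(each reading ± 0.5 percentage points)

1. the flask that comes out highest in amount of J, in percent of the Q charged, or "all alike" when all lie within 1.5 percentage points (cedar / alder / birch / all alike)
2. J at the end, in percent of the Q charged, cedar
3. J at the end, in percent of the Q charged, alder
4. J at the end, in percent of the Q charged, birch



**Making.** In cedar, alder and birch, Q is the limiting reagent, since [Q] is below [Z]. In cedar, a rate constant of 0.183 /M/h should leave 59.9% of Q at the end. In birch, 1.76 /M/h should leave 5.34%, and conversion of Q should reach its midpoint at 2.98 h.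

**Losing.** Late in green, Q gone but not present as J comes to 8.5 percentage points. Taking mean J as 2/3 of its last reading, I read for green, at 10 °C, the loss constant λ, the share of J lost per hour, as 0.201 /h.

**Joining.** Before the midpoint I count making without loss, and after it loss without making. So J is the converted Q times exp(−λ × time after midpoint).

**Weak link.** Violet's deficit reads −0.1 points, which gives no rate. I put its scatter in instead, a rough ceiling on violet's λ of 0.00479 /h. The activation energy of the loss then has a rough floor, 80.2 kJ/mol. With that floor, birch gets a λ of 0.0299 /h, so my reckoning puts its J near 56.9%. With the same floor, alder's time comes to 12.8 lifetimes of J, so I expect little J in alder. Cedar's reckoned conversion of Q, 40.1%, stands below birch's reckoned J, so I commit to birch.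

**The forecast.** It says birch, with cedar 40%, alder 0.5%, birch 66%, noting “The loss does not slow as Q and Z fall.” Its birch stands above my reckoning.

**The flask.** Cedar gives 40.5%, alder 2.13%, birch 69.6%, so birch leads. Left until 200 h, birch holds 3.04% of J, so J there is a passing stock. Read back through the joined rule, birch's effective λ is 0.0182 /h. Against green's 0.201 /h, that corresponds to an effective activation energy of 101 kJ/mol.

    Q + Z → J + X (k = 0.00324 /M/s, Ea = 49.0 kJ/mol)
    J → L (k = 8.13 × 10⁻⁵ /s, Ea = 100 kJ/mol)
    J ⇌ D (K = 12.0, k = 9.44 × 10⁻⁵ /s, Ea = 91.0 kJ/mol, ΔH = −24.0 kJ/mol)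
    J ⇌ G (K = 2.37, k = 3.44 × 10⁻⁵ /s, Ea = 96.0 kJ/mol, ΔH = −46.0 kJ/mol)
    (constants at 20 °C)

**Next flask.** For alder repeated at 5 °C, λ becomes 0.0929 /h and the midpoint 1.35 h, so, counting its charge of Q as converted, J should be 17.7%. That repeat gives 21.4%.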